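**Remark (assumption):** prostaglandin numbering is used throughout (C1 = ester carbon, C8 and C12 = ring carbons bearing the two chains, C9 = ketone, C15 = acetoxy carbon). The SMILES is read as (8R,12S,15S), 5Z,13E, i.e. PGA2 methyl ester 15-acetate.

## Retrosynthetic overview

1. Target 17 ⇐ O15-acetylation of 16 ⇐ methanolysis of PGA2 1,15-lactone 15. The feature used is that the C1 ester carbon and the C15 oxygen are both acylated, so they can be tied together for a time as a 13-membered lactone (C1–C8, C12–C15, O15) fused to the cyclopentenone at C8/C12.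
2. 15 ⇐ Z-selective ring-closing metathesis forming C5=C6 from ester 14 (allyl on C8, hex-5-enoate on O15).
3. 14 ⇐ esterification of alcohol 12 with acid 13 ⇐ desilylation of 11 ⇐ α′-allylation (C7–C8) of enone 8, trans to C12.
4. 8 ⇐ oxidation of 7 ⇐ nickel-catalysed anti alkenylation (C12–C13) of monoacetate 5 with the borate of boronate 4 ⇐ hydroboration of silyl ether 2 of alkynol 1.
5. Ring order: the cyclopentene ring is bought; the 13-membered lactone is the only ring formed (step 8) and is opened again in step 9.

Key step: step 8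

## Route

Step 1
Reactants: 1 (S)-oct-1-yn-3-ol
Product: 2 (S)-tert-butyldimethyl(oct-1-yn-3-yloxy)silane
Conditions: TBSCl, imidazole, DMF, 0 °C to rt
Reagents that add atoms: tert-butyldimethylsilyl chloride, CC(C)(C)[Si](C)(C)Cl
Why: Imidazole-promoted silylation of a secondary propargylic alcohol is routine silyl ether formation, and the bought C15 centre is not touched.

Step 2
Reactants: 2 (S)-tert-butyldimethyl(oct-1-yn-3-yloxy)silane
Product: 4 (4R,5R)-2-[(1E,3S)-3-(tert-butyldimethylsilyloxy)oct-1-enyl]-4,5-dimethyl-1,3,2-dioxaborolane, via catechol boronate 3 (not isolated)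
Conditions: catecholborane, Cy2BH (10 mol%), THF, rt; then (2R,3R)-butane-2,3-diol, rt
Reagents that add atoms: catecholborane, B1Oc2ccccc2O1; (2R,3R)-butane-2,3-diol, C[C@@H](O)[C@@H](C)O
Why: Dialkylborane-catalysed syn hydroboration of the terminal alkyne puts boron on the terminal carbon and gives the E-alkenylboronate (the future C13=C14), and transesterification then exchanges the catechol ester for the aliphatic diol ester that forms a reactive borate.

Step 3
Reactants: 4 (4R,5R)-2-[(1E,3S)-3-(tert-butyldimethylsilyloxy)oct-1-enyl]-4,5-dimethyl-1,3,2-dioxaborolane; 5 (1R,4S)-cis-4-acetoxycyclopent-2-en-1-ol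
Product: 7 (1R,4R)-4-[(1E,3S)-3-(tert-butyldimethylsilyloxy)oct-1-enyl]cyclopent-2-en-1-ol (trans), via lithium methylborate 6 (not isolated)
Conditions: 4 (1.8 equiv), MeLi, THF, 0 °C; then 5, NiCl2(PPh3)2 (10 mol%), NaI, t-BuCN, THF, rt to 40 °C
Reagents that add atoms: none
Why: In this nickel-catalysed allylic substitution with a lithium alkenylborate, the acetate is ionised with inversion to a π-allylnickel and the alkenyl group is delivered from the metal at the terminus remote from the carbinol, so the 1,4-product forms with overall inversion and C12 is set trans to the hydroxyl from the bought acetate centre.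

Step 4
Reactants: 7 (1R,4R)-4-[(1E,3S)-3-(tert-butyldimethylsilyloxy)oct-1-enyl]cyclopent-2-en-1-ol
Product: 8 (S)-4-[(1E,3S)-3-(tert-butyldimethylsilyloxy)oct-1-enyl]cyclopent-2-en-1-one
Conditions: Dess–Martin periodinane, CH2Cl2, 0 °C to rt
Reagents that add atoms: none
Why: Dess–Martin oxidation of the secondary allylic alcohol is base-free, so the C12 hydrogen, which becomes γ to the new carbonyl and is doubly allylic, should not migrate.

Step 5
Reactants: 8 (S)-4-[(1E,3S)-3-(tert-butyldimethylsilyloxy)oct-1-enyl]cyclopent-2-en-1-one; 9 allyl bromide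
Product: 11 (4S,5R)-5-allyl-4-[(1E,3S)-3-(tert-butyldimethylsilyloxy)oct-1-enyl]cyclopent-2-en-1-one, via lithium enolate 10 (not isolated)
Conditions: LDA (1.05 equiv), THF, −78 °C; then 9 (3 equiv), DMPU, −78 to −40 °C; AcOH quench at −78 °C
Reagents that add atoms: none
Why: Kinetic deprotonation of the enone with LDA takes the α′-methylene proton (cross-conjugated enolate), and SN2 allylation of the lithium enolate occurs on the face opposite the adjacent C12 alkenyl group, which sets C8 trans to C12, also the thermodynamically preferred arrangement.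

Step 6
Reactants: 11 (4S,5R)-5-allyl-4-[(1E,3S)-3-(tert-butyldimethylsilyloxy)oct-1-enyl]cyclopent-2-en-1-one
Product: 12 (4S,5R)-5-allyl-4-[(1E,3S)-3-hydroxyoct-1-enyl]cyclopent-2-en-1-one
Conditions: HF·pyridine, pyridine, THF, 0 °C to rt
Reagents that add atoms: none
Why: Buffered HF·pyridine desilylation frees the C15 alcohol without the basic fluoride that would epimerise C8 or move the enone double bond into the ring-fusion position.

Step 7
Reactants: 12 (4S,5R)-5-allyl-4-[(1E,3S)-3-hydroxyoct-1-enyl]cyclopent-2-en-1-one; 13 hex-5-enoic acid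
Product: 14 (1E,3S)-1-[(1S,5R)-5-allyl-4-oxocyclopent-2-en-1-yl]oct-1-en-3-yl hex-5-enoate
Conditions: EDC·HCl, DMAP (0.1 equiv), CH2Cl2, 0 °C to rt
Reagents that add atoms: none
Why: Steglich esterification acylates the secondary allylic alcohol without breaking the C15–O bond, so 15S is retained, and catalytic DMAP at 0 °C is too weak a base to isomerise the enone.

Step 8
Reactants: 14 (1E,3S)-1-[(1S,5R)-5-allyl-4-oxocyclopent-2-en-1-yl]oct-1-en-3-yl hex-5-enoate
Product: 15 PGA2 1,15-lactone [(5Z,13E,15S)-9-oxoprosta-5,10,13-trien-15-olide, 8R,12S]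
Conditions: cyclometalated N-adamantyl/N-(2,6-diisopropylphenyl) NHC–Ru nitrato 2-isopropoxybenzylidene catalyst (7.5 mol%), ClCH2CH2Cl, 3 mM, 60 °C, static vacuum
Reagents that add atoms: none
Why: The ruthenium alkylidene loads on one of the two monosubstituted alkenes (most likely the unhindered hexenoate terminus), undergoes [2+2] cycloaddition with the other vinyl group, and the ruthenacyclobutane cycloreverts with loss of ethylene to form C5=C6. This is Z-selective macrocyclic ring-closing olefin metathesis of an α,ω-diene ester with a cyclometalated NHC–ruthenium catalyst, a known reaction type for 13- to 20-membered lactones. The 13-membered 1,15-lactone (C1–C8, C12–C15 and O15) is closed end-to-end between two terminal vinyl groups, and no stereocentre is created. Z geometry is set by the catalyst, whose chelated N-adamantyl NHC enforces a side-bound ruthenacycle with both substituents pointing away from the N-aryl group, and it should persist because this catalyst class hardly re-enters Z-disubstituted alkenes. The step needs chemoselectivity for the two vinyl groups over C13=C14 and C10=C11 and ring closure over oligomerisation: the E-alkene is 1,2-disubstituted between two branched carbons, the enone alkene is electron-poor, closure of the allyl group onto C13 would need a trans-fused bicyclo[3.3.0]octene, and 3 mM concentration with removal of ethylene favours the macrocycle. The C1–O15 ester bridge is not part of the target and serves only to make the olefination intramolecular and base-free, so C8, C12 and the enone are left alone.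

Step 9
Reactants: 15 PGA2 1,15-lactone
Product: 16 PGA2 methyl ester [methyl (5Z,13E,15S)-15-hydroxy-9-oxoprosta-5,10,13-trien-1-oate]
Conditions: 1-hydroxy-3-isothiocyanato-1,1,3,3-tetrabutyldistannoxane (10 mol%), MeOH/toluene 1:1, 70 °C
Reagents that add atoms: methanol, CO
Why: Distannoxane-catalysed transesterification in a large excess of methanol opens the lactone at the C1 acyl carbon under neutral conditions, so the C15–O bond, the C8 and C12 centres and the enone are not disturbed.

Step 10
Reactants: 16 PGA2 methyl ester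
Product: 17 PGA2 methyl ester 15-acetate (target)
Conditions: Ac2O, pyridine, CH2Cl2, 0 °C to rt
Reagents that add atoms: acetic anhydride, CC(=O)OC(C)=O
Why: Acetylation of the secondary allylic alcohol with acetic anhydride/pyridine is acyl transfer at oxygen and retains the 15S configuration.

## Compound list

1 | (S)-oct-1-yn-3-ol | CCCCC[C@@H](C#C)O | starting material
2 | (S)-tert-butyldimethyl(oct-1-yn-3-yloxy)silane | CCCCC[C@@H](C#C)O[Si](C)(C)C(C)(C)C | intermediate
3 | 2-[(1E,3S)-3-(tert-butyldimethylsilyloxy)oct-1-enyl]-1,3,2-benzodioxaborole (catechol boronate, not isolated) | CCCCC[C@@H](/C=C/B1Oc2ccccc2O1)O[Si](C)(C)C(C)(C)C | intermediate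
4 | (4R,5R)-2-[(1E,3S)-3-(tert-butyldimethylsilyloxy)oct-1-enyl]-4,5-dimethyl-1,3,2-dioxaborolane | CCCCC[C@@H](/C=C/B1O[C@H](C)[C@@H](C)O1)O[Si](C)(C)C(C)(C)C | intermediate
5 | (1R,4S)-cis-4-acetoxycyclopent-2-en-1-ol | CC(=O)O[C@@H]1C=C[C@H](O)C1 | starting material
6 | lithium methylborate of 4 (B-methyl ate complex, not isolated) | [Li+].CCCCC[C@@H](/C=C/[B-]1(C)O[C@H](C)[C@@H](C)O1)O[Si](C)(C)C(C)(C)C | intermediate
7 | (1R,4R)-4-[(1E,3S)-3-(tert-butyldimethylsilyloxy)oct-1-enyl]cyclopent-2-en-1-ol (trans) | CCCCC[C@@H](/C=C/[C@H]1C=C[C@H](O)C1)O[Si](C)(C)C(C)(C)C | intermediate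
8 | (S)-4-[(1E,3S)-3-(tert-butyldimethylsilyloxy)oct-1-enyl]cyclopent-2-en-1-one | CCCCC[C@@H](/C=C/[C@H]1C=CC(=O)C1)O[Si](C)(C)C(C)(C)C | intermediate
9 | allyl bromide | C=CCBr | starting material
10 | lithium cross-conjugated (C8–C9) enolate of 8 (not isolated) | [Li+].CCCCC[C@@H](/C=C/[C@H]1C=CC([O-])=C1)O[Si](C)(C)C(C)(C)C | intermediate
11 | (4S,5R)-5-allyl-4-[(1E,3S)-3-(tert-butyldimethylsilyloxy)oct-1-enyl]cyclopent-2-en-1-one | CCCCC[C@@H](/C=C/[C@H]1C=CC(=O)[C@@H]1CC=C)O[Si](C)(C)C(C)(C)C | intermediate
12 | (4S,5R)-5-allyl-4-[(1E,3S)-3-hydroxyoct-1-enyl]cyclopent-2-en-1-one | CCCCC[C@@H](/C=C/[C@H]1C=CC(=O)[C@@H]1CC=C)O | intermediate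
13 | hex-5-enoic acid | OC(=O)CCCC=C | starting material
14 | (1E,3S)-1-[(1S,5R)-5-allyl-4-oxocyclopent-2-en-1-yl]oct-1-en-3-yl hex-5-enoate | CCCCC[C@@H](/C=C/[C@H]1C=CC(=O)[C@@H]1CC=C)OC(=O)CCCC=C | intermediate
15 | PGA2 1,15-lactone | CCCCC[C@H]1/C=C/[C@H]2C=CC(=O)[C@@H]2C/C=C\CCCC(=O)O1 | intermediate
16 | PGA2 methyl ester | CCCCC[C@H](O)/C=C/[C@H]1C=CC(=O)[C@@H]1C/C=C\CCCC(=O)OC | intermediate
17 | PGA2 methyl ester 15-acetate | CCCCC[C@@H](/C=C/[C@H]1C=CC(=O)[C@@H]1C/C=C\CCCC(=O)OC)OC(C)=O | target

## Step count and risks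

Total step count: 10. Longest linear sequence: 10 steps (1 → 17); compounds 5, 9 and 13 enter as bought partners.

**Risk 1, step 8 (ring-closing metathesis).** Intermolecular metathesis could outrun ring closure and give oligomers, the catalyst could be slowed by chelation to the enone or ester, or Z-selectivity could be incomplete in this rigid ring. The fallback is ring-closing alkyne metathesis followed by semihydrogenation. It sets out from enone 8: the lithium enolate 10 is alkylated with 1-bromobut-2-yne to give the trans 5-(but-2-ynyl) enone F1. HF·pyridine then gives the alcohol F2, and Steglich esterification with hept-5-ynoic acid gives the diyne ester F3. A molybdenum alkylidyne tris(triphenylsilanolate) catalyst in toluene with 5 Å molecular sieves closes the 13-membered cycloalkyne, 5,6-didehydro-PGA2 1,15-lactone F4, with loss of but-2-yne. Lindlar hydrogenation (Pd/CaCO3/Pb, quinoline, H2) fixes the Z-alkene by syn addition and rejoins the route at lactone 15.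

**Risk 2, step 5 (α′-allylation).** Proton exchange between the product and unreacted enolate could lead to double allylation, and deprotonation at the γ-carbon C12 could shift the double bond or erode the C12 configuration. The fallback builds the ring substitution by three-component conjugate addition and enolate trapping. It sets out from silyl ether 2: hydrozirconation with Cp2Zr(H)Cl and iodination give the (S,E)-vinyl iodide F5. Lithium–iodine exchange (t-BuLi) and Me2Zn give the alkenyl zincate, which adds to commercial (R)-4-(tert-butyldimethylsilyloxy)cyclopent-2-en-1-one anti to the silyloxy group. The enolate is trapped with allyl iodide/HMPA trans to the new chain to give the 2-allyl-3-alkenyl-4-silyloxycyclopentanone F6. Aqueous HF in MeCN removes both silyl groups to give the β-hydroxy ketone F7, and warm aqueous acetic acid dehydrates it (PGE-to-PGA type elimination) to rejoin the route at alcohol 12.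

**Risk 3, step 9 (methanolysis).** Acyl transfer at the hindered secondary allylic ester could be slow, and prolonged heating could allow conjugate addition of methanol to the enone or migration of the enone double bond. The fallback separates ring opening from esterification. It sets out from lactone 15: hydrolysis with porcine liver esterase in pH 7 phosphate buffer/acetone at rt gives PGA2 F8, and the acid is methylated with TMSCHN2 in MeOH/toluene at 0 °C to rejoin the route at methyl ester 16.

## Further compounds

F1 | step 8 | (4S,5R)-5-(but-2-yn-1-yl)-4-[(1E,3S)-3-(tert-butyldimethylsilyloxy)oct-1-enyl]cyclopent-2-en-1-one | CCCCC[C@@H](/C=C/[C@H]1C=CC(=O)[C@@H]1CC#CC)O[Si](C)(C)C(C)(C)C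
F2 | step 8 | (4S,5R)-5-(but-2-yn-1-yl)-4-[(1E,3S)-3-hydroxyoct-1-enyl]cyclopent-2-en-1-one | CCCCC[C@@H](/C=C/[C@H]1C=CC(=O)[C@@H]1CC#CC)O
F3 | step 8 | (1E,3S)-1-[(1S,5R)-5-(but-2-yn-1-yl)-4-oxocyclopent-2-en-1-yl]oct-1-en-3-yl hept-5-ynoate | CCCCC[C@@H](/C=C/[C@H]1C=CC(=O)[C@@H]1CC#CC)OC(=O)CCCC#CC
F4 | step 8 | 5,6-didehydro-PGA2 1,15-lactone (13-membered cycloalkyne) | CCCCC[C@H]1/C=C/[C@H]2C=CC(=O)[C@@H]2CC#CCCCC(=O)O1
F5 | step 5 | (S,E)-tert-butyl[(1-iodooct-1-en-3-yl)oxy]dimethylsilane | CCCCC[C@@H](/C=C/I)O[Si](C)(C)C(C)(C)C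
F6 | step 5 | (2R,3R,4R)-2-allyl-4-(tert-butyldimethylsilyloxy)-3-[(1E,3S)-3-(tert-butyldimethylsilyloxy)oct-1-enyl]cyclopentan-1-one | CCCCC[C@@H](/C=C/[C@H]1[C@H](O[Si](C)(C)C(C)(C)C)CC(=O)[C@@H]1CC=C)O[Si](C)(C)C(C)(C)C
F7 | step 5 | (2R,3R,4R)-2-allyl-4-hydroxy-3-[(1E,3S)-3-hydroxyoct-1-enyl]cyclopentan-1-one | CCCCC[C@@H](/C=C/[C@H]1[C@H](O)CC(=O)[C@@H]1CC=C)O
F8 | step 9 | PGA2 [(5Z,13E,15S)-15-hydroxy-9-oxoprosta-5,10,13-trien-1-oic acid] | CCCCC[C@H](O)/C=C/[C@H]1C=CC(=O)[C@@H]1C/C=C\CCCC(=O)O
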